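Longipinane labels are used (C1 ketone; C4, C11 cyclobutane CH; C5, C10 substituted cyclobutane carbons; C6 CMe2; C7 CHOH; C8, C9 isovalerate and angelate carbons). The cycloheptane is closed last by ring-closing metathesis that joins C7 and C8; osmylation of the new alkene anti to the C9 angelate then sets both carbinols. The step exploits the cyclobutane of the bicyclo[3.1.1]heptenone: the bonds at C5 and C10 that point away from the enone bridge are nearly parallel and about 3 Å apart, so a CMe2–vinyl arm on C5 and an acyloxyallyl arm on C10 are held ready to close. This diene comes from a vinylketene [2+2] adduct whose isobutyrate tether delivers C6 and C7.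

Key step: step 15

Remark: 1 and 5 are taken as commercial, the same C1–C11 labels are used for the corresponding carbons of all intermediates, and the two chiral catalysts (steps 4 and 13) are specified by the facial sense they must deliver, the enantiomeric catalyst being used if the observed sense is opposite.

Step 1
Reactants: 1 1,1-diethoxy-3-methylbut-2-ene
Product: 2 (2E)-4,4-diethoxy-2-methylbut-2-en-1-ol
Conditions: SeO2 (0.3 equiv), t-BuOOH, CH2Cl2, 0 °C to rt
Reagents that add atoms: selenium dioxide, O=[Se]=O (oxygen carrier); tert-butyl hydroperoxide, CC(C)(C)OO (terminal oxidant)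
Why: Riley allylic oxidation (ene reaction, then [2,3]-sigmatropic shift) hydroxylates the methyl group trans to the chain, which fixes the E alkene that later places the C10 methyl syn to the enone bridge.

Step 2
Reactants: 2 (2E)-4,4-diethoxy-2-methylbut-2-en-1-ol
Product: 4 (2E)-2-methyl-4-oxobut-2-en-1-yl 2-methylpropanoate, via acetal ester 3 (not isolated)
Conditions: i-PrCOCl, pyridine, DMAP (cat.), CH2Cl2, 0 °C; then 1 M HCl, THF, rt
Reagents that add atoms: isobutyryl chloride, CC(C)C(Cl)=O; water, O
Why: DMAP-catalysed acylation of the primary allylic alcohol followed by acid hydrolysis of the enal acetal should leave the ester and the E alkene untouched; the isobutyrate is both the protecting group of the C9 oxygen and the later source of C6, C7 and the gem-dimethyl group.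

Step 3
Reactants: 5 tert-butyl 3-methylbut-2-enoate
Product: 6 tert-butyl{[1-(tert-butoxy)-3-methylbuta-1,3-dien-1-yl]oxy}dimethylsilane
Conditions: LiN(i-Pr)2, THF/DMPU, −78 °C; TBSCl, −78 °C to rt
Reagents that add atoms: tert-butyldimethylsilyl chloride, C[Si](C)(Cl)C(C)(C)C
Why: γ-Deprotonation gives the extended lithium dienolate, which is O-silylated to the silyl ketene acetal needed for the vinylogous Mukaiyama aldol; its ketene acetal geometry is of no consequence.

Step 4
Reactants: 4 (2E)-2-methyl-4-oxobut-2-en-1-yl 2-methylpropanoate; 6 silyl dienol ether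
Product: 7 tert-butyl (2E,5S,6E)-5-hydroxy-3,7-dimethyl-8-(2-methylpropanoyloxy)octa-2,6-dienoate
Conditions: SiCl4, chiral N,N'-dimethyl-1,1'-binaphthyl-2,2'-diamine-derived bisphosphoramide (5 mol %, enantiomer giving Si-face attack), i-Pr2NEt (cat.), CH2Cl2, −78 °C
Reagents that add atoms: none
Why: Lewis base-activated SiCl4 catalysis of the vinylogous Mukaiyama aldol joins the γ-carbon of the dienolate to the enal; the chiral silyl cation complex should direct attack to the Si face and so set the carbinol (future C1) as S, and the open transition state should give the E 2-ene.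

Step 5
Reactants: 7 tert-butyl (2E,5S,6E)-5-hydroxy-3,7-dimethyl-8-(2-methylpropanoyloxy)octa-2,6-dienoate
Product: 10 (2E,5S,6E)-5-(tert-butyldimethylsilyloxy)-3,7-dimethyl-8-(2-methylpropanoyloxy)octa-2,6-dienoic acid, via silyl ether 8 (not isolated), via trimethylsilyl ester 9 (not isolated)
Conditions: TBSOTf, 2,6-lutidine, CH2Cl2, −78 °C; then TMSOTf, 0 °C to rt; pH 5 aqueous work-up
Reagents that add atoms: tert-butyldimethylsilyl triflate, C[Si](C)(OS(=O)(=O)C(F)(F)F)C(C)(C)C
Why: Silylation of the alcohol and silyl triflate-mediated cleavage of the tert-butyl ester (loss of 2-methylpropene, hydrolysis of the silyl ester on work-up) should free the acid in one flask without touching the isobutyrate, which a hydroxide hydrolysis would not spare.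

Step 6
Reactants: 10 (2E,5S,6E)-5-(tert-butyldimethylsilyloxy)-3,7-dimethyl-8-(2-methylpropanoyloxy)octa-2,6-dienoic acid
Product: 13 [4-(tert-butyldimethylsilyloxy)-7-methyl-2-methylidene-6-oxobicyclo[3.1.1]heptan-7-yl]methyl 2-methylpropanoate (C5 cyclobutanone; C10 methyl syn to the three-carbon bridge; C1 silyloxy group on the side of the carbonyl bridge), via acid chloride 11 (not isolated), via vinylketene 12 (not isolated)
Conditions: 1-chloro-N,N,2-trimethylprop-1-en-1-amine, CH2Cl2, 0 °C; then slow addition to Et3N, toluene, 110 °C (0.01 M)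
Reagents that add atoms: none
Why: 1,4-Dehydrochlorination gives the vinylketene, whose intramolecular crossed [2+2] cycloaddition (ketene carbonyl carbon to the less substituted alkene carbon) should give the bicyclo[3.1.1]heptan-6-one; the E alkene puts the methyl syn and the acyloxymethyl arm anti to the three-carbon bridge, and the silyloxy carbon adopts the conformation free of allylic 1,3-strain with the cis methyl (hydrogen toward the methyl, silyloxy anti to C10), which decides the alkene face attacked and so sets C4, C10 and C11 in the required absolute sense.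

Step 7
Reactants: 13 bicyclic cyclobutanone isobutyrate
Product: 15 methyl oxalate of the tricyclic aldol lactone (seven-membered lactone C5–CMe2–C(=O)–O–CH2–C10; oxalate oxygen on C5 syn to the three-carbon bridge), via lithium aldolate 14 (not isolated)
Conditions: LiN(i-Pr)2, THF (0.02 M), −78 °C; then ClC(O)CO2Me, −78 to 0 °C
Reagents that add atoms: methyl chlorooxoacetate, COC(=O)C(Cl)=O
Why: Intramolecular aldol lactonisation: the ester enolate of the isobutyrate tether can only reach the face of the strained, non-enolisable cyclobutanone that is anti to the three-carbon bridge, so C6 is bonded to C5 on the required face, and the tertiary alkoxide is trapped as its methyl oxalate for deoxygenation.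

Step 8
Reactants: 15 methyl oxalate of the aldol lactone
Product: 16 tricyclic lactone (C5–H syn to the three-carbon bridge)
Conditions: Bu3SnH, AIBN (cat.), toluene, 110 °C
Reagents that add atoms: none
Why: Barton–McCombie-type radical deoxygenation of the tertiary oxalate; the C5 radical is tied into the lactone ring, so hydrogen can only be delivered to the face syn to the three-carbon bridge, which gives the C5 configuration of the target.

Step 9
Reactants: 16 tricyclic lactone
Product: 17 lactol of 16 (anomer mixture)
Conditions: i-Bu2AlH, CH2Cl2, −78 °C; aqueous potassium sodium tartrate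
Reagents that add atoms: none
Why: Partial reduction of the α-quaternary lactone should stop at the tetrahedral aluminium lactolate at low temperature and give the lactol, a masked C7 aldehyde.

Step 10
Reactants: 17 lactol
Product: 18 bicyclic alcohol (C5 bears CMe2–CH=CH2 and C10 bears CH2OH, both anti to the three-carbon bridge; C1 silyl ether; C3 exocyclic methylene)
Conditions: Ph3PCH3Br, KOt-Bu, THF, 0 to 50 °C
Reagents that add atoms: methylenetriphenylphosphorane, C=P(c1ccccc1)(c1ccccc1)c1ccccc1
Why: Wittig methylenation of the open hydroxy aldehyde form of the lactol installs the C7 vinyl group and at the same time opens the tether to free the C9 primary alcohol.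

Step 11
Reactants: 18 bicyclic silyl ether alcohol
Product: 19 bicyclic diol (C1 secondary alcohol; C9 primary alcohol)
Conditions: Bu4NF, THF, rt to 40 °C
Reagents that add atoms: none
Why: Fluoride-mediated cleavage of the secondary silyl ether, to which the alkenes and the primary alcohol are inert.

Step 12
Reactants: 19 bicyclic diol
Product: 21 4,6-dimethyl-7-(2-methylbut-3-en-2-yl)-2-oxobicyclo[3.1.1]hept-3-ene-6-carbaldehyde (C9 aldehyde and C5 arm both anti to the enone bridge), via deconjugated keto aldehyde 20 (not isolated)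
Conditions: Dess–Martin periodinane, NaHCO3, CH2Cl2, rt; then DBU (0.3 equiv), rt
Reagents that add atoms: none
Why: Dess–Martin oxidation converts both alcohols, and DBU then moves the exocyclic alkene into conjugation through the C2 dienolate (the bridgehead C11 cannot enolise) to give the verbenone-type enone; the C1 stereocentre that steered the cycloaddition is erased as planned.

Step 13
Reactants: 21 enone aldehyde
Product: 22 6-[(1R)-1-hydroxyprop-2-en-1-yl]-4,6-dimethyl-7-(2-methylbut-3-en-2-yl)bicyclo[3.1.1]hept-3-en-2-one
Conditions: Zn(CH=CH2)2 (from CH2=CHMgBr and ZnCl2), (+)-3-exo-morpholinoisoborneol [(+)-MIB, 10 mol %, enantiomer giving Re-face attack], toluene, −20 to 0 °C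
Reagents that add atoms: divinylzinc, C=C[Zn]C=C
Why: Amino alcohol-catalysed enantioselective vinylzinc addition to the non-enolisable aldehyde, chemoselective over the enone; the ligand should direct vinyl transfer to the Re face and so set C9 (R in 22), the substrate itself offering no useful facial bias.

Step 14
Reactants: 22 vinyl carbinol
Product: 23 (1R)-1-[4,6-dimethyl-7-(2-methylbut-3-en-2-yl)-2-oxobicyclo[3.1.1]hept-3-en-6-yl]prop-2-en-1-yl (2Z)-2-methylbut-2-enoate
Conditions: angelic acid, 2,4,6-trichlorobenzoyl chloride, Et3N, toluene, rt; then 22, toluene, 80 °C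
Reagents that add atoms: angelic acid, C/C=C(/C)C(O)=O
Why: Yamaguchi mixed-anhydride esterification is the established way to acylate a hindered alcohol with angelic acid without Z-to-E isomerisation to the tiglate.

Step 15
Reactants: 23 angelate diene
Product: 24 9-angeloyloxylongipina-2,7-dien-1-one
Conditions: second-generation Hoveyda–Grubbs catalyst (10 mol %), 1,4-benzoquinone (20 mol %), toluene (2 mM), 80 °C, argon sparge
Reagents that add atoms: none
Why: Ring-closing olefin metathesis: the ruthenium alkylidene loads onto the less hindered allylic ester vinyl group at C8, forms a ruthenacyclobutane with the neopentylic vinyl group at C7 and expels ethene, which creates the C7=C8 bond. The closest known reaction type is the ring-closing metathesis of 1,8-dienes flanked by quaternary carbons to cycloheptenes. The seven-membered ring (C5–C6–C7=C8–C9–C10 plus C4 or C11) is closed by this intramolecular alkene–alkylidene exchange between two arms that sit cis on the 1,3-positions of the cyclobutane. No stereocentre is created and the ring size enforces the Z alkene; C5, C9 and C10 are untouched. The step needs ring closure to outrun cross-metathesis at the C8 vinyl group and must spare the angelate and enone alkenes: the rigid cyclobutane holds the two vinyl groups within bonding distance, high dilution disfavours dimers, the two other alkenes are trisubstituted and electron-poor, and benzoquinone suppresses ruthenium hydride isomerisation.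

Step 16
Reactants: 24 9-angeloyloxylongipina-2,7-dien-1-one
Product: 25 9-angeloyloxy-7,8-dihydroxylongipin-2-en-1-one (7-OH and 8-OH cis to each other and trans to the 9-ester)
Conditions: OsO4 (5 mol %), N-methylmorpholine N-oxide, acetone/H2O, 0 °C
Reagents that add atoms: osmium tetroxide, O=[Os](=O)(=O)=O (oxygen carrier); N-methylmorpholine N-oxide, C[N+]1([O-])CCOCC1 (terminal oxidant)
Why: Catalytic syn-dihydroxylation of the only electron-rich alkene; OsO4 should add to the ring face anti to the pseudo-axial allylic C9 ester, which sets C7 and C8 cis to each other and trans to the C9 oxygen.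

Step 17
Reactants: 25 9-angeloyloxy-7,8-dihydroxylongipin-2-en-1-one
Product: 26 CNP0251293.1 (9-angeloyloxy-7-hydroxy-8-isovaleryloxylongipin-2-en-1-one)
Conditions: 2-aminoethyl diphenylborinate (10 mol %), isovaleryl chloride, i-Pr2NEt, MeCN, rt
Reagents that add atoms: isovaleryl chloride, CC(C)CC(Cl)=O
Why: Borinic acid-catalysed monoacylation of the cis-1,2-diol through its tetracoordinate borinate should acylate the less hindered C8 oxygen and leave the neopentylic C7 hydroxyl next to the gem-dimethyl carbon free.

Compound list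
1 | 1,1-diethoxy-3-methylbut-2-ene | CCOC(OCC)C=C(C)C | starting material
2 | (2E)-4,4-diethoxy-2-methylbut-2-en-1-ol | CCOC(OCC)/C=C(\C)CO | intermediate
3 | (2E)-4,4-diethoxy-2-methylbut-2-en-1-yl 2-methylpropanoate (not isolated) | CCOC(OCC)/C=C(\C)COC(=O)C(C)C | intermediate
4 | (2E)-2-methyl-4-oxobut-2-en-1-yl 2-methylpropanoate | O=C/C=C(\C)COC(=O)C(C)C | intermediate
5 | tert-butyl 3-methylbut-2-enoate | CC(C)=CC(=O)OC(C)(C)C | starting material
6 | tert-butyl{[1-(tert-butoxy)-3-methylbuta-1,3-dien-1-yl]oxy}dimethylsilane (ketene acetal geometry not defined) | C=C(C)C=C(OC(C)(C)C)O[Si](C)(C)C(C)(C)C | intermediate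
7 | tert-butyl (2E,5S,6E)-5-hydroxy-3,7-dimethyl-8-(2-methylpropanoyloxy)octa-2,6-dienoate | CC(C)(C)OC(=O)/C=C(\C)C[C@H](O)/C=C(\C)COC(=O)C(C)C | intermediate
8 | 5-O-TBS ether of 7 (not isolated) | CC(C)(C)OC(=O)/C=C(\C)C[C@H](O[Si](C)(C)C(C)(C)C)/C=C(\C)COC(=O)C(C)C | intermediate
9 | trimethylsilyl ester of 10 (not isolated) | C[Si](C)(C)OC(=O)/C=C(\C)C[C@H](O[Si](C)(C)C(C)(C)C)/C=C(\C)COC(=O)C(C)C | intermediate
10 | (2E,5S,6E)-5-(tert-butyldimethylsilyloxy)-3,7-dimethyl-8-(2-methylpropanoyloxy)octa-2,6-dienoic acid | OC(=O)/C=C(\C)C[C@H](O[Si](C)(C)C(C)(C)C)/C=C(\C)COC(=O)C(C)C | intermediate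
11 | acid chloride of 10 (not isolated) | ClC(=O)/C=C(\C)C[C@H](O[Si](C)(C)C(C)(C)C)/C=C(\C)COC(=O)C(C)C | intermediate
12 | vinylketene from 11 by loss of HCl (not isolated) | O=C=CC(=C)C[C@H](O[Si](C)(C)C(C)(C)C)/C=C(\C)COC(=O)C(C)C | intermediate
13 | [4-(tert-butyldimethylsilyloxy)-7-methyl-2-methylidene-6-oxobicyclo[3.1.1]heptan-7-yl]methyl 2-methylpropanoate (methyl syn and acyloxymethyl anti to the three-carbon bridge; silyloxy on the carbonyl-bridge side) | O=C1[C@@H]2C(=C)C[C@H](O[Si](C)(C)C(C)(C)C)[C@H]1[C@]2(C)COC(=O)C(C)C | intermediate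
14 | lithium aldolate of the tricyclic lactone (not isolated) | CC1(C)C(=O)OC[C@]2(C)[C@H]3C(=C)C[C@H](O[Si](C)(C)C(C)(C)C)[C@@H]2[C@@]13[O-].[Li+] | intermediate
15 | methyl oxalate of the tricyclic aldol lactone | CC1(C)C(=O)OC[C@]2(C)[C@H]3C(=C)C[C@H](O[Si](C)(C)C(C)(C)C)[C@@H]2[C@@]13OC(=O)C(=O)OC | intermediate
16 | tricyclic lactone (C5–H syn to the three-carbon bridge) | CC1(C)C(=O)OC[C@]2(C)[C@H]3C(=C)C[C@H](O[Si](C)(C)C(C)(C)C)[C@@H]2[C@@H]13 | intermediate
17 | lactol of 16 (anomer mixture) | CC1(C)C(O)OC[C@]2(C)[C@H]3C(=C)C[C@H](O[Si](C)(C)C(C)(C)C)[C@@H]2[C@@H]13 | intermediate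
18 | bicyclic alcohol with C5 CMe2–vinyl arm and C10 CH2OH (both anti), C1 silyl ether, C3 exocyclic methylene | C=CC(C)(C)[C@H]1[C@@H]2C(=C)C[C@H](O[Si](C)(C)C(C)(C)C)[C@H]1[C@]2(C)CO | intermediate
19 | bicyclic diol (C1–OH, C9–OH) | C=CC(C)(C)[C@H]1[C@@H]2C(=C)C[C@H](O)[C@H]1[C@]2(C)CO | intermediate
20 | deconjugated keto aldehyde (not isolated) | C=CC(C)(C)[C@H]1[C@@H]2C(=C)CC(=O)[C@H]1[C@]2(C)C=O | intermediate
21 | 4,6-dimethyl-7-(2-methylbut-3-en-2-yl)-2-oxobicyclo[3.1.1]hept-3-ene-6-carbaldehyde | C=CC(C)(C)[C@H]1[C@@H]2C(C)=CC(=O)[C@H]1[C@]2(C)C=O | intermediate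
22 | 6-[(1R)-1-hydroxyprop-2-en-1-yl]-4,6-dimethyl-7-(2-methylbut-3-en-2-yl)bicyclo[3.1.1]hept-3-en-2-one | C=CC(C)(C)[C@H]1[C@@H]2C(C)=CC(=O)[C@H]1[C@]2(C)[C@H](O)C=C | intermediate
23 | (1R)-1-[4,6-dimethyl-7-(2-methylbut-3-en-2-yl)-2-oxobicyclo[3.1.1]hept-3-en-6-yl]prop-2-en-1-yl (2Z)-2-methylbut-2-enoate | C=CC(C)(C)[C@H]1[C@@H]2C(C)=CC(=O)[C@H]1[C@]2(C)[C@H](OC(=O)/C(C)=C\C)C=C | intermediate
24 | 9-angeloyloxylongipina-2,7-dien-1-one | C/C=C(/C)C(=O)O[C@@H]1C=CC(C)(C)[C@@H]2[C@H]3C(=O)C=C(C)[C@@H]2[C@@]13C | intermediate
25 | 9-angeloyloxy-7,8-dihydroxylongipin-2-en-1-one | C/C=C(/C)C(=O)O[C@@H]1[C@@H](O)[C@@H](O)C(C)(C)[C@@H]2[C@H]3C(=O)C=C(C)[C@@H]2[C@@]13C | intermediate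
26 | CNP0251293.1 (9-angeloyloxy-7-hydroxy-8-isovaleryloxylongipin-2-en-1-one) | C/C=C(/C)C(=O)O[C@@H]1[C@@H](OC(=O)CC(C)C)[C@@H](O)C(C)(C)[C@@H]2[C@H]3C(=O)C=C(C)[C@@H]2[C@@]13C | target

Total step count: 17. Longest linear sequence: 16 steps (steps 1, 2 and 4–17; step 3 prepares the second fragment).

Steps most likely to fail

Step 15 (ring-closing metathesis). Loading of the catalyst and ring closure at the neopentylic C7 vinyl group may be slow, so that intermolecular metathesis at the C8 vinyl group or catalyst decay takes over. The fallback is a relay ring-closing metathesis that sets out from 21 and comes back at 24. Hept-1-en-6-yne is hydrozirconated at the alkyne with Cp2Zr(H)Cl, transmetalated with Me2Zn and added to aldehyde 21 under the same (+)-MIB control to give the relay allylic alcohol F3. Yamaguchi angeloylation as in step 14 gives the relay ester F4. With second-generation Grubbs catalyst the ruthenium loads on the unhindered terminal alkene, expels cyclopentene and is thereby delivered intramolecularly to C8, from where closure onto the C7 vinyl group gives 24.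

Step 6 (ketene cycloaddition). The alkene is inductively deactivated by its two allylic oxygen substituents, so cycloaddition may be slower than ketene oligomerisation; deprotonation at the CH2 instead of the methyl group may divert the acid chloride into a dienylketene, and the face selectivity may be incomplete. The fallback is a keteniminium cycloaddition that sets out from 10 and comes back at 13. The acid chloride 11 is quenched with pyrrolidine to give the pyrrolidine amide F1. Triflic anhydride and 2,4,6-collidine in 1,2-dichloroethane at 80 °C convert it into the more electrophilic vinylketeniminium triflate, which undergoes the same crossed [2+2] cycloaddition to give the cyclobutaniminium triflate F2. Hydrolysis with aqueous NaHCO3 gives 13.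

Step 16 (dihydroxylation). Osmylation of the angelate alkene may compete (loss of chemoselectivity), or the facial selectivity may be incomplete. The fallback dihydroxylates before the angelate is introduced; it sets out from 22 and comes back at 26. Alcohol 22 is silylated (Et3SiCl, imidazole) to the triethylsilyl ether F5, and ring-closing metathesis as in step 15 gives the silyloxy cycloheptene F6. OsO4 with N-methylmorpholine N-oxide adds anti to the bulky silyloxy group to give the diol F7, and borinic acid-catalysed isovaleroylation as in step 17 gives the C8 ester F8. HF·pyridine removes the silyl group to give the C7,C9-diol C8-isovalerate F9. Yamaguchi angeloylation then takes place at the C9 hydroxyl, the C7 hydroxyl next to the gem-dimethyl carbon being the more hindered, and gives 26.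

Further compounds
F1 | step 6 | pyrrolidine amide of acid 10 | O=C(/C=C(\C)C[C@H](O[Si](C)(C)C(C)(C)C)/C=C(\C)COC(=O)C(C)C)N1CCCC1
F2 | step 6 | cyclobutaniminium triflate (pyrrolidinium ylidene analogue of 13) | C1CC[N+](C1)=C1[C@@H]2C(=C)C[C@H](O[Si](C)(C)C(C)(C)C)[C@H]1[C@]2(C)COC(=O)C(C)C.[O-]S(=O)(=O)C(F)(F)F
F3 | step 15 | relay allylic alcohol, 6-[(1R,2E)-1-hydroxyocta-2,7-dien-1-yl] analogue of 22 | C=CC(C)(C)[C@H]1[C@@H]2C(C)=CC(=O)[C@H]1[C@]2(C)[C@H](O)/C=C/CCCC=C
F4 | step 15 | relay angelate ester of F3 | C=CC(C)(C)[C@H]1[C@@H]2C(C)=CC(=O)[C@H]1[C@]2(C)[C@H](OC(=O)/C(C)=C\C)/C=C/CCCC=C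
F5 | step 16 | triethylsilyl ether of 22 | C=CC(C)(C)[C@H]1[C@@H]2C(C)=CC(=O)[C@H]1[C@]2(C)[C@H](O[Si](CC)(CC)CC)C=C
F6 | step 16 | 9-(triethylsilyloxy)longipina-2,7-dien-1-one | CC[Si](CC)(CC)O[C@@H]1C=CC(C)(C)[C@@H]2[C@H]3C(=O)C=C(C)[C@@H]2[C@@]13C
F7 | step 16 | 7,8-dihydroxy-9-(triethylsilyloxy)longipin-2-en-1-one | CC[Si](CC)(CC)O[C@@H]1[C@@H](O)[C@@H](O)C(C)(C)[C@@H]2[C@H]3C(=O)C=C(C)[C@@H]2[C@@]13C
F8 | step 16 | 7-hydroxy-8-isovaleryloxy-9-(triethylsilyloxy)longipin-2-en-1-one | CC[Si](CC)(CC)O[C@@H]1[C@@H](OC(=O)CC(C)C)[C@@H](O)C(C)(C)[C@@H]2[C@H]3C(=O)C=C(C)[C@@H]2[C@@]13C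
F9 | step 16 | 7,9-dihydroxy-8-isovaleryloxylongipin-2-en-1-one | O[C@@H]1[C@@H](OC(=O)CC(C)C)[C@@H](O)C(C)(C)[C@@H]2[C@H]3C(=O)C=C(C)[C@@H]2[C@@]13C
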